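**Remarks on the chemistry (assumptions)**

- The C4 hydroxyl or C4 ether centres of 3, 4, 5, 9 and 14 are expected as epimer mixtures and are left undefined in the SMILES. Each of them is ionised to a planar cation before it is used, so this has no effect on the route.
- (+)-Dihydromyricetin, (+)-catechin and (−)-catechin are taken as the commercial, enantiopure samples.

## Analysis of the target

The target is a B-type proanthocyanidin trimer, gallocatechin-(4α→8)-catechin-(4β→8)-ent-catechin. It consists of three 2-arylchroman-3-ol units (ring A from phloroglucinol, pyran ring C, aryl ring B at C2) joined by two bonds from C4 of one ring C to C8 of the next ring A. There are eight stereocentres: C2, C3 and C4 of the top (2R,3S)-gallocatechin unit, C2, C3 and C4 of the middle (2R,3S)-catechin unit, and C2 and C3 of the bottom (2S,3R)-ent-catechin unit. All three units are 2,3-trans; the C4–aryl bond of the top unit is trans to its O-3, whereas that of the middle unit is cis to its O-3. Thirteen phenols (one pyrogallol, two catechols, three rings A) and three secondary alcohols make the free compound sensitive to air and base, and both interflavan bonds are benzylic to very electron-rich rings and therefore labile to acid. The six C2/C3 centres can be bought with the monomers, so the real problems are the two C4 centres, C8 against C6 in each arylation, and chain growth between units that can all act as nucleophiles. The middle C4 is the hard one, because a free arene adds to the C4 cation of a 2,3-trans flavan anti to O-3 and gives the trans bond. The strategy rests on one feature: O-3 of the middle unit and O-3 of the bottom unit are both hydroxyls that can be joined by a short diester, and C8 of the bottom ring A, held in this way, can reach C4 of the middle unit only on the face that carries O-3.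

## Retrosynthetic reasoning

**17 to 16.** The last operation should only uncover hydroxyl groups. All thirteen phenols and the top O-3 are therefore carried as benzyl ethers, which fall in one neutral hydrogenolysis, so that the free polyphenol never meets acid, base or a Lewis acid.

**16 to 15.** The two free hydroxyls of 16, O-3 of the middle and of the bottom unit, are reconnected through a glutarate diester. This cuts no skeletal bond; it turns the cis interflavan bond into part of a ring. The forward reaction is a plain methanolysis, which is safe because 15 has no free phenol.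

**15 to 14 (key disconnection).** The C4(middle)–C8(bottom) bond is cut. It is the only bond of the skeleton whose configuration cannot be had from free partners, so it is the one that is made within the tether. Forward, C4 of the middle unit must become a cation, the tethered ring A must bond through C8 and not C6, and ring closure must beat reaction between molecules. This bond is formed last among the C–C bonds, so the more strained cis linkage never sees a second Lewis-acid coupling.

**14 to 9 and 13.** The ester bond at O-3 of the middle unit is cut. This divides the molecule into a dimer electrophile 9 and the bottom unit already carrying its half of the tether, 13. Compound 13 comes from 11 by opening of the cyclic anhydride 12, and 11 from 10 by etherification of the four phenols.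

**9 to 8.** The C4–O bond of the middle unit is cut, that is, a benzylic oxidation in the forward sense. The leaving group must go in after the top–middle bond exists, because a unit with a C4 leaving group could not act as the nucleophile in the first coupling. It must go in before the tether, because afterwards two C4 methylene groups would compete.

**8 to 5 and 7.** The C4(top)–C8(middle) bond is cut. Here the wanted 3,4-trans arrangement is the natural result of attack anti to O-3, so an untethered coupling is enough. The top O-3 is a benzyl ether in 5 and the O-3 of 7 is free, so 8 has exactly one hydroxyl, at the position where the tether must later be attached.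

**5 to 1, and 7 to 6.** The C4 oxygen of the electrophile 5 is not made by oxidation. It is the C4 carbonyl oxygen position of 1, reduced (3), exchanged for an ether leaving group (4) and kept while O-3 is benzylated. C2 and C3 of the top unit come unchanged from 1 via 2. Compound 7 is 6 with its phenols etherified.

## Alternatives that were turned down

**Alternative 1: ring C of the top unit by a hetero-Diels–Alder reaction.**
- Disconnection: C3–C4 and O1–C2 of the top ring C, so that the gallocatechin unit is assembled last on a carbinol carbon already bonded to C8 of the middle unit.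
- Forward key step: acid ionises the ortho-hydroxy diarylcarbinol A3. The cation, in its quinone-methide form with the ring A phenol oxygen, adds the (E)-styrylboronate A2 in an inverse-demand [4+2] cycloaddition and gives the C3 boronate A1. The C–B bond is then oxidised to the hydroxyl with retention.
- For it: two bonds, one ring and three stereocentres arise in one step. The E geometry of A2 becomes the 2,3-trans relation. No unit has to be nucleophile and electrophile at once, so chain growth is not an issue; on this point it is stronger than step 6, which needs an excess of 7.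
- Against it: the three new centres are fixed only relative to each other. Their sense relative to the five centres already in A3 would rest on remote induction across the C4–C8 bond, for which the structure offers no reason. The C3/C4 relation depends on the endo or exo placement of the aryl group. Boron lowers the nucleophilicity of the alkene, while the donor-laden cation is a sluggish heterodiene that the free ring A positions of A3 can capture instead. Above all, A3 already contains the middle–bottom cis bond, which this disconnection does not make.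
- Comparison: after A1 the step count is similar (oxidation, hydrogenolysis), but before it a top unit must be built from achiral parts and the cis bond solved separately. The chosen route buys C2 and C3 of the top unit in 1 and spends its one stereochemical device where it is needed.

**Alternative 2: ring C of the middle unit by epoxide opening.**
- Disconnection: O1–C2 of the middle ring C, with the middle unit grown on an acylated ring A that already carries the top unit.
- Forward key step: in the chalcone epoxide A5 the free phenol ortho to the top unit opens the trans epoxide at its benzylic carbon with inversion (6-endo) and gives the 2,3-trans dihydroflavonol ketone A4.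
- For it: A4 brings C4 of the middle unit in at the ketone level, so the later C4 leaving group would come from a hydride reduction and not from a benzylic oxidation of a dimer. On this point it is stronger than step 7. The opening is stereospecific.
- Against it: C2 and C3 of the middle unit, which come with 6, would have to be set by an enantioselective epoxidation under reagent control on a substrate that already holds three stereocentres. The phenol can also attack the carbon next to the ketone (5-exo) and give a benzofuranone. The centre next to the ketone can epimerise, and the β-aryloxy ketone can reopen in base. The acyl group deactivates the ring that the top cation must alkylate on the way to A5. A4 is also still a dimer: the cis bond to the bottom unit is unmade and would again need the tether.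
- Comparison: several steps (enone formation, epoxidation, cyclisation, reduction) replace one etherification of 6. The chosen route accepts the oxidation of 8 as the price for keeping both stereocentres of the middle unit from the chiral pool.

**Alternative 3: ring C of the top unit by ring expansion of a dihydrobenzofuran.**
- Disconnection: O1–C2 and C3–O of the top ring C, traced back to a five-membered ring.
- Forward key step: acid ionises the exocyclic benzylic carbinol of A7, O1 bridges the cation to a three-membered oxonium ion, and water opens it at the former furan C2. The five-membered ring becomes the pyran ring of A6 with a new C3 hydroxyl.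
- For it: anti opening fixes the 2,3-trans relation. The C4 centre is set beforehand in the five-membered ring, where the trans arrangement is the stable one. A6 has the top O-3 as its only free hydroxyl; this differentiation is as good as the one the chosen route gets by benzylating 4, but the target does not need it.
- Against it: the opening must occur at the non-benzylic carbon of the bridged ion. Most of the positive charge sits on the carbon bearing the tribenzyloxyphenyl ring, so water is expected there, which only returns A7 or its carbinol epimer. The expansion would then depend on reversible acid conditions, and those are what the interflavan bonds of A7 tolerate least. A7 is a trimer-level compound whose top unit has three contiguous centres made from achiral parts, and the middle C4 is again not addressed.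
- Comparison: the chosen route carries all its sensitive cations at low temperature with a catalytic Lewis acid and takes the top unit's centres from 1.

Key step: step 11

## Route

**Step 1**
Reactants: 1 (+)-dihydromyricetin
Product: 2 (2R,3R)-5,7-bis(benzyloxy)-3-hydroxy-2-[3,4,5-tris(benzyloxy)phenyl]chroman-4-one
Conditions: BnBr (5.5 equiv), K2CO3, DMF, rt, argon
Reagents that add atoms: benzyl bromide, BrCc1ccccc1
Why: Williamson etherification of the five phenols; carbonate does not deprotonate the aliphatic 3-OH, which stays free. C2 and C3 are not touched, and the 2,3-trans isomer is also the more stable one.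

**Step 2**
Reactants: 2 penta-O-benzyldihydromyricetin
Product: 3 5,7,3',4',5'-penta-O-benzyl-flavan-3,4-diol of the gallocatechin series (C2 and C3 as in gallocatechin, 2,3-trans; C4 epimers)
Conditions: NaBH4, THF/EtOH, 0 °C to rt
Reagents that add atoms: none
Why: Hydride reduction of the aryl ketone to the benzylic alcohol. The configuration formed at C4 does not matter, because this centre is ionised in steps 3 and 6.

**Step 3**
Reactants: 3 penta-O-benzyl-flavan-3,4-diol
Product: 4 5,7,3',4',5'-penta-O-benzyl-4-(2-ethoxyethoxy)gallocatechin (3-OH free; C4 epimers)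
Conditions: 2-ethoxyethanol/CH2Cl2 (1:3), PPTS (cat.), rt
Reagents that add atoms: 2-ethoxyethanol, CCOCCO
Why: SN1 solvolytic etherification: the C4 hydroxyl is benzylic to a ring with ortho and para oxygen donors and ionises under mild acid, and the large excess of alcohol traps the cation. The non-benzylic 3-OH cannot ionise and is unchanged.

**Step 4**
Reactants: 4 4-(2-ethoxyethoxy)-penta-O-benzylgallocatechin
Product: 5 3,5,7,3',4',5'-hexa-O-benzyl-4-(2-ethoxyethoxy)gallocatechin (C4 epimers)
Conditions: NaH, BnBr, Bu4NI (cat.), DMF, 0 °C to rt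
Reagents that add atoms: benzyl bromide, BrCc1ccccc1
Why: Williamson etherification of the remaining secondary alcohol. The C4 ether is stable to base and no stereocentre is affected.

**Step 5**
Reactants: 6 (+)-catechin
Product: 7 5,7,3',4'-tetra-O-benzyl-(+)-catechin (2R,3S; 3-OH free)
Conditions: BnBr (4.4 equiv), K2CO3, DMF, rt, argon
Reagents that add atoms: benzyl bromide, BrCc1ccccc1
Why: Williamson etherification of the four phenols under carbonate; the secondary alcohol is not alkylated.

**Step 6**
Reactants: 5 hexa-O-benzyl-4-(2-ethoxyethoxy)gallocatechin; 7 tetra-O-benzylcatechin (4 equiv, excess recovered)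
Product: 8 3,5,7,3',4',5'-hexa-O-benzylgallocatechin-(4α→8)-5,7,3',4'-tetra-O-benzylcatechin (top unit 3,4-trans; the only free hydroxyl is O-3 of the catechin unit)
Conditions: Me3SiOTf (0.2 equiv), CH2Cl2, −78 °C; Et3N quench
Reagents that add atoms: none
Why: Lewis-acid-promoted intermolecular Friedel–Crafts alkylation (flavan coupling): the C4 ether of 5 ionises and C8 of 7, the least hindered and most nucleophilic ring A position, adds to the cation anti to the 3-benzyloxy group, which sets the top C4 as 4α (3,4-trans). The excess of 7 suppresses self-condensation of 5 and further alkylation of 8; capture by the free 3-OH of 7 is reversible, whereas C-alkylation is not.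

**Step 7**
Reactants: 8 benzylated gallocatechin-(4α→8)-catechin dimer
Product: 9 dimer 8 bearing a 2-ethoxyethoxy group at C4 of the catechin unit (3-OH free; new C4 as epimers)
Conditions: DDQ (2 equiv), 2-ethoxyethanol (5 equiv), CH2Cl2, rt
Reagents that add atoms: 2-ethoxyethanol, CCOCCO
Why: DDQ benzylic oxidation by hydride abstraction from the only C4 methylene para and ortho to ring A oxygens, with capture of the cation by the alcohol. The top C4 methine is flanked by two ortho-disubstituted aryl rings and cannot easily become planar, and plain benzyl ethers are not oxidised under these conditions.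

**Step 8**
Reactants: 10 (−)-catechin
Product: 11 5,7,3',4'-tetra-O-benzyl-ent-catechin (2S,3R; 3-OH free)
Conditions: BnBr (4.4 equiv), K2CO3, DMF, rt, argon
Reagents that add atoms: benzyl bromide, BrCc1ccccc1
Why: Williamson etherification of the four phenols, as in step 5.

**Step 9**
Reactants: 11 tetra-O-benzyl-ent-catechin; 12 glutaric anhydride
Product: 13 hydrogen glutarate of 11 (5,7,3',4'-tetra-O-benzyl-ent-catechin 3-O-(4-carboxybutanoate))
Conditions: DMAP (cat.), pyridine, 50 °C
Reagents that add atoms: none
Why: DMAP-catalysed ring opening of the cyclic anhydride by the secondary alcohol. Each anhydride molecule can acylate only once, so the half-ester forms without diester.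

**Step 10**
Reactants: 9 C4-(2-ethoxyethoxy) dimer; 13 hydrogen glutarate of tetra-O-benzyl-ent-catechin
Product: 14 glutarate diester joining O-3 of the catechin unit of 9 to O-3 of 11
Conditions: DCC, DMAP (cat.), CH2Cl2, 0 °C to rt
Reagents that add atoms: none
Why: Steglich esterification under neutral to basic conditions, which keep the acid-labile C4 ether and all stereocentres intact.

**Step 11 (key step)**
Reactants: 14 glutarate diester
Product: 15 glutarate-bridged tetradeca-O-benzyl gallocatechin-(4α→8)-catechin-(4β→8)-ent-catechin (middle unit 3,4-cis; 14-membered bridge from O-3 of the middle unit to O-3 of the bottom unit)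
Conditions: Me3SiOTf (0.3 equiv), CH2Cl2 (0.5 mM, slow addition of 14), −40 to −20 °C; Et3N quench
Reagents that add atoms: none
Why: Me3SiOTf silylates the 2-ethoxyethyl ether oxygen at C4 of the middle unit and the ether leaves, giving a benzylic cation stabilised by the ring A oxygens (a quinone-methide-like oxocarbenium ion). C8 of the tethered ent-catechin ring A adds to it and loss of the proton restores the arene; this is an intramolecular Friedel–Crafts alkylation whose closest known relative is the Lewis-acid coupling of two flavan-3-ol units joined through their O-3 atoms by a diacid linker. The ring that closes is the 14-membered macrocycle C4–C3–O–CO–(CH2)3–CO–O–C3–C2–O1–C8a–C8, formed by exo attack on the exocyclic C4 terminus of the cation under high dilution. The new stereocentre, C4 of the middle unit, is controlled by the tether: the glutarate leaves from O-3 on the face opposite to the C2 aryl group and is too short to pass around the heterocycle, so the arene can bond only on that face and the new bond is cis to O-3 (4β). Closure through C6 of the bottom ring would give the same ring size, but C8 has only one benzyloxy neighbour and lies nearer to C3 across the chroman, so it should be preferred. Ring closure is favoured over reaction between molecules by the high dilution; C8 of the middle unit is already substituted, and the remaining free ring A positions can react only intermolecularly. The top–middle bond, the esters and the benzyl ethers should survive because the Lewis acid is catalytic and the temperature is low.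

**Step 12**
Reactants: 15 glutarate-bridged benzylated trimer
Product: 16 tetradeca-O-benzyl gallocatechin-(4α→8)-catechin-(4β→8)-ent-catechin with free 3-OH on the middle and bottom units
Conditions: K2CO3 (cat.), MeOH/THF (1:1), 40 °C
Reagents that add atoms: none
Why: Base-catalysed transesterification with methanol cleaves both ester links and releases the tether as its dimethyl ester. Without free phenols, the benzyl ethers, the interflavan bonds and all stereocentres are stable to methoxide.

**Step 13**
Reactants: 16 benzylated trimer diol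
Product: 17 gallocatechin-(4α→8)-catechin-(4β→8)-ent-catechin (target)
Conditions: H2 (1 atm), Pd(OH)2/C, THF/MeOH/H2O, rt; filtration under argon, lyophilisation
Reagents that add atoms: none
Why: Catalytic hydrogenolysis of the fourteen benzyl ethers in neutral medium, which spares the acid-labile interflavan bonds and the chroman C–O bonds. No stereocentre is involved.

## Compound list

1 | (+)-dihydromyricetin, (2R,3R) | Oc1cc(O)c2c(c1)O[C@H](c1cc(O)c(O)c(O)c1)[C@@H](O)C2=O | starting material
2 | 5,7,3',4',5'-penta-O-benzyldihydromyricetin, (2R,3R) | c3ccccc3COc1cc(OCc3ccccc3)c2c(c1)O[C@H](c1cc(OCc3ccccc3)c(OCc3ccccc3)c(OCc3ccccc3)c1)[C@@H](O)C2=O | intermediate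
3 | 5,7,3',4',5'-penta-O-benzyl-flavan-3,4-diol, gallocatechin series, 2,3-trans, C4 epimers | c3ccccc3COc1cc(OCc3ccccc3)c2c(c1)O[C@H](c1cc(OCc3ccccc3)c(OCc3ccccc3)c(OCc3ccccc3)c1)[C@@H](O)C2O | intermediate
4 | 5,7,3',4',5'-penta-O-benzyl-4-(2-ethoxyethoxy)gallocatechin, 3-OH free, C4 epimers | c3ccccc3COc1cc(OCc3ccccc3)c2c(c1)O[C@H](c1cc(OCc3ccccc3)c(OCc3ccccc3)c(OCc3ccccc3)c1)[C@@H](O)C2OCCOCC | intermediate
5 | 3,5,7,3',4',5'-hexa-O-benzyl-4-(2-ethoxyethoxy)gallocatechin, C4 epimers | c3ccccc3COc1cc(OCc3ccccc3)c2c(c1)O[C@H](c1cc(OCc3ccccc3)c(OCc3ccccc3)c(OCc3ccccc3)c1)[C@@H](OCc3ccccc3)C2OCCOCC | intermediate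
6 | (+)-catechin, (2R,3S) | Oc1cc(O)c2c(c1)O[C@H](c1ccc(O)c(O)c1)[C@@H](O)C2 | starting material
7 | 5,7,3',4'-tetra-O-benzyl-(+)-catechin | c3ccccc3COc1cc(OCc3ccccc3)c2c(c1)O[C@H](c1ccc(OCc3ccccc3)c(OCc3ccccc3)c1)[C@@H](O)C2 | intermediate
8 | hexa-O-benzylgallocatechin-(4α→8)-tetra-O-benzylcatechin, free 3-OH on the catechin unit | c3ccccc3COc1cc(OCc3ccccc3)c2c(c1)O[C@H](c1cc(OCc3ccccc3)c(OCc3ccccc3)c(OCc3ccccc3)c1)[C@@H](OCc3ccccc3)[C@@H]2c1c(OCc3ccccc3)cc(OCc3ccccc3)c2c1O[C@H](c1ccc(OCc3ccccc3)c(OCc3ccccc3)c1)[C@@H](O)C2 | intermediate
9 | dimer 8 with 4-(2-ethoxyethoxy) on the catechin unit, 3-OH free, C4 epimers | c3ccccc3COc1cc(OCc3ccccc3)c2c(c1)O[C@H](c1cc(OCc3ccccc3)c(OCc3ccccc3)c(OCc3ccccc3)c1)[C@@H](OCc3ccccc3)[C@@H]2c1c(OCc3ccccc3)cc(OCc3ccccc3)c2c1O[C@H](c1ccc(OCc3ccccc3)c(OCc3ccccc3)c1)[C@@H](O)C2OCCOCC | intermediate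
10 | (−)-catechin (ent-catechin), (2S,3R) | Oc1cc(O)c2c(c1)O[C@@H](c1ccc(O)c(O)c1)[C@H](O)C2 | starting material
11 | 5,7,3',4'-tetra-O-benzyl-ent-catechin | c3ccccc3COc1cc(OCc3ccccc3)c2c(c1)O[C@@H](c1ccc(OCc3ccccc3)c(OCc3ccccc3)c1)[C@H](O)C2 | intermediate
12 | glutaric anhydride | O=C1CCCC(=O)O1 | starting material
13 | hydrogen glutarate of 11 | c3ccccc3COc1cc(OCc3ccccc3)c2c(c1)O[C@@H](c1ccc(OCc3ccccc3)c(OCc3ccccc3)c1)[C@H](OC(=O)CCCC(=O)O)C2 | intermediate
14 | glutarate diester of 9 (O-3, catechin unit) and 11 (O-3) | c3ccccc3COc1cc(OCc3ccccc3)c2c(c1)O[C@H](c1cc(OCc3ccccc3)c(OCc3ccccc3)c(OCc3ccccc3)c1)[C@@H](OCc3ccccc3)[C@@H]2c1c(OCc3ccccc3)cc(OCc3ccccc3)c2c1O[C@H](c1ccc(OCc3ccccc3)c(OCc3ccccc3)c1)[C@@H](OC(=O)CCCC(=O)O[C@@H]4Cc5c(OCc3ccccc3)cc(OCc3ccccc3)cc5O[C@H]4c1ccc(OCc3ccccc3)c(OCc3ccccc3)c1)C2OCCOCC | intermediate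
15 | glutarate-bridged benzylated trimer, middle unit 3,4-cis | c3ccccc3COc1cc(OCc3ccccc3)c2c(c1)O[C@H](c1cc(OCc3ccccc3)c(OCc3ccccc3)c(OCc3ccccc3)c1)[C@@H](OCc3ccccc3)[C@@H]2c1c(OCc3ccccc3)cc(OCc3ccccc3)c2c1O[C@H](c1ccc(OCc3ccccc3)c(OCc3ccccc3)c1)[C@@H](OC(=O)CCCC4=O)[C@H]2c1c(OCc3ccccc3)cc(OCc3ccccc3)c2c1O[C@@H](c1ccc(OCc3ccccc3)c(OCc3ccccc3)c1)[C@H](O4)C2 | intermediate
16 | tetradeca-O-benzyl trimer with free 3-OH on the middle and bottom units | c3ccccc3COc1cc(OCc3ccccc3)c2c(c1)O[C@H](c1cc(OCc3ccccc3)c(OCc3ccccc3)c(OCc3ccccc3)c1)[C@@H](OCc3ccccc3)[C@@H]2c1c(OCc3ccccc3)cc(OCc3ccccc3)c2c1O[C@H](c1ccc(OCc3ccccc3)c(OCc3ccccc3)c1)[C@@H](O)[C@H]2c1c(OCc3ccccc3)cc(OCc3ccccc3)c2c1O[C@@H](c1ccc(OCc3ccccc3)c(OCc3ccccc3)c1)[C@H](O)C2 | intermediate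
17 | gallocatechin-(4α→8)-catechin-(4β→8)-ent-catechin (CNP0155646.2) | Oc1cc(O)c2c(c1)O[C@H](c1cc(O)c(O)c(O)c1)[C@@H](O)[C@@H]2c1c(O)cc(O)c2c1O[C@H](c1ccc(O)c(O)c1)[C@@H](O)[C@H]2c1c(O)cc(O)c2c1O[C@@H](c1ccc(O)c(O)c1)[C@H](O)C2 | target

## Step count and least certain steps

Total step count: 13. Longest linear sequence: 10 steps (steps 1, 2, 3, 4, 6, 7, 10, 11, 12, 13).

**Step 11 (key step).**
- What may go wrong: ring closure through C6 of the bottom ring A in place of C8, since both close a 14-membered ring. Because the bottom unit belongs to the enantiomeric series, the fit of the macrocyclic transition state is not assured; if closure is slow, alkylation between molecules at free ring A positions or acid-induced scission of the top–middle bond may take over.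
- Fallback (a shorter tether): on a model of the chroman, C8 is closer to C3 than C6 is, so a shorter bridge should sharpen the preference for C8 and keep the face control. Setting out from 11, opening of succinic anhydride (DMAP, pyridine) would give the hydrogen succinate of 11 F1. Steglich esterification of F1 with 9 would give the succinate diester F2. Me3SiOTf at high dilution would close the 13-membered succinate-bridged trimer F3. Methanolysis (K2CO3, MeOH/THF) would bring the route back at 16.

**Step 7.**
- What may go wrong: hydride abstraction at another benzylic position, over-oxidation of C4 to the ketone, or oxidative breakage of the interflavan bond, since this oxidation is applied to a dimer rather than to a monomer.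
- Fallback (oxidise at the monomer stage and change the order of the two couplings): setting out from 7, DDQ and 2-ethoxyethanol would give 5,7,3',4'-tetra-O-benzyl-4-(2-ethoxyethoxy)catechin F4. Esterification of F4 with 13 (DCC, DMAP) would give the dimer-level diester F5. Me3SiOTf at high dilution would close the glutarate-bridged octa-O-benzyl catechin-(4β→8)-ent-catechin F6. Coupling of F6 (slight excess) with 5 under Me3SiOTf at −78 °C, at the only free C8, would bring the route back at 15.

**Step 6.**
- What may go wrong: self-condensation of the electrophile through its own free C8 and further alkylation of the product, leading to chain growth; incomplete preference for C8 and for the α face.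
- Fallback (cap the electrophile with bromine): setting out from 5, NBS (CH2Cl2, −10 °C, NaHCO3) would give 8-bromo-hexa-O-benzyl-4-(2-ethoxyethoxy)gallocatechin F7, which cannot act as a nucleophile. Coupling of F7 with a small excess of 7 (Me3SiOTf, −78 °C) would give the 8-bromo dimer F8. Bromine–lithium exchange (n-BuLi, 3 equiv, THF, −78 °C) followed by a methanol quench would bring the route back at 8.

**Step 1.**
- What may go wrong: base-induced opening of the flavanonol ring through its enolate with loss of configuration at C2 and C3, dehydrogenation to the flavonol, incomplete etherification of the hydrogen-bonded 5-OH, and air oxidation of the pyrogallol ring.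
- Fallback (start from the flavan and introduce the C4 oxygen by oxidation): commercial, though costly, (+)-gallocatechin F9 would be benzylated on its five phenols (BnBr, K2CO3, DMF) to 5,7,3',4',5'-penta-O-benzylgallocatechin F10. NaH and BnBr would give 3,5,7,3',4',5'-hexa-O-benzylgallocatechin F11. DDQ with 2-ethoxyethanol would bring the route back at 5.

**Step 10.**
- What may go wrong: slow acylation of the hindered 3-OH of 9, which lies between the C2 aryl group and the C4 ether, so that the activated acid rearranges to the unreactive N-acylurea; loss of the C4 ether on long reaction times.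
- Fallback (reverse the order of the two acylations): setting out from 9, the small anhydride 12 (DMAP, pyridine) would acylate the hindered alcohol and give the hydrogen glutarate of 9 F12. Yamaguchi esterification of F12 with the less hindered alcohol 11 (2,4,6-trichlorobenzoyl chloride, Et3N, DMAP, toluene) would bring the route back at 14.

## Further compounds

F1 | step 11 | hydrogen succinate of 11 | c3ccccc3COc1cc(OCc3ccccc3)c2c(c1)O[C@@H](c1ccc(OCc3ccccc3)c(OCc3ccccc3)c1)[C@H](OC(=O)CCC(=O)O)C2
F2 | step 11 | succinate diester of 9 (O-3, catechin unit) and 11 (O-3) | c3ccccc3COc1cc(OCc3ccccc3)c2c(c1)O[C@H](c1cc(OCc3ccccc3)c(OCc3ccccc3)c(OCc3ccccc3)c1)[C@@H](OCc3ccccc3)[C@@H]2c1c(OCc3ccccc3)cc(OCc3ccccc3)c2c1O[C@H](c1ccc(OCc3ccccc3)c(OCc3ccccc3)c1)[C@@H](OC(=O)CCC(=O)O[C@@H]4Cc5c(OCc3ccccc3)cc(OCc3ccccc3)cc5O[C@H]4c1ccc(OCc3ccccc3)c(OCc3ccccc3)c1)C2OCCOCC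
F3 | step 11 | succinate-bridged benzylated trimer, middle unit 3,4-cis, 13-membered bridge | c3ccccc3COc1cc(OCc3ccccc3)c2c(c1)O[C@H](c1cc(OCc3ccccc3)c(OCc3ccccc3)c(OCc3ccccc3)c1)[C@@H](OCc3ccccc3)[C@@H]2c1c(OCc3ccccc3)cc(OCc3ccccc3)c2c1O[C@H](c1ccc(OCc3ccccc3)c(OCc3ccccc3)c1)[C@@H](OC(=O)CCC4=O)[C@H]2c1c(OCc3ccccc3)cc(OCc3ccccc3)c2c1O[C@@H](c1ccc(OCc3ccccc3)c(OCc3ccccc3)c1)[C@H](O4)C2
F4 | step 7 | 5,7,3',4'-tetra-O-benzyl-4-(2-ethoxyethoxy)catechin, 3-OH free, C4 epimers | c3ccccc3COc1cc(OCc3ccccc3)c2c(c1)O[C@H](c1ccc(OCc3ccccc3)c(OCc3ccccc3)c1)[C@@H](O)C2OCCOCC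
F5 | step 7 | glutarate diester of F4 (O-3) and 11 (O-3) | c3ccccc3COc1cc(OCc3ccccc3)c2c(c1)O[C@H](c1ccc(OCc3ccccc3)c(OCc3ccccc3)c1)[C@@H](OC(=O)CCCC(=O)O[C@@H]4Cc5c(OCc3ccccc3)cc(OCc3ccccc3)cc5O[C@H]4c1ccc(OCc3ccccc3)c(OCc3ccccc3)c1)C2OCCOCC
F6 | step 7 | glutarate-bridged octa-O-benzyl catechin-(4β→8)-ent-catechin, 3,4-cis | c3ccccc3COc1cc(OCc3ccccc3)c2c(c1)O[C@H](c1ccc(OCc3ccccc3)c(OCc3ccccc3)c1)[C@@H](OC(=O)CCCC4=O)[C@H]2c1c(OCc3ccccc3)cc(OCc3ccccc3)c2c1O[C@@H](c1ccc(OCc3ccccc3)c(OCc3ccccc3)c1)[C@H](O4)C2
F7 | step 6 | 8-bromo-3,5,7,3',4',5'-hexa-O-benzyl-4-(2-ethoxyethoxy)gallocatechin, C4 epimers | c3ccccc3COc1cc(OCc3ccccc3)c2c(c1Br)O[C@H](c1cc(OCc3ccccc3)c(OCc3ccccc3)c(OCc3ccccc3)c1)[C@@H](OCc3ccccc3)C2OCCOCC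
F8 | step 6 | 8-bromo-hexa-O-benzylgallocatechin-(4α→8)-tetra-O-benzylcatechin, free 3-OH on the catechin unit | c3ccccc3COc1cc(OCc3ccccc3)c2c(c1Br)O[C@H](c1cc(OCc3ccccc3)c(OCc3ccccc3)c(OCc3ccccc3)c1)[C@@H](OCc3ccccc3)[C@@H]2c1c(OCc3ccccc3)cc(OCc3ccccc3)c2c1O[C@H](c1ccc(OCc3ccccc3)c(OCc3ccccc3)c1)[C@@H](O)C2
F9 | step 1 | (+)-gallocatechin, (2R,3S) | Oc1cc(O)c2c(c1)O[C@H](c1cc(O)c(O)c(O)c1)[C@@H](O)C2
F10 | step 1 | 5,7,3',4',5'-penta-O-benzylgallocatechin | c3ccccc3COc1cc(OCc3ccccc3)c2c(c1)O[C@H](c1cc(OCc3ccccc3)c(OCc3ccccc3)c(OCc3ccccc3)c1)[C@@H](O)C2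
F11 | step 1 | 3,5,7,3',4',5'-hexa-O-benzylgallocatechin | c3ccccc3COc1cc(OCc3ccccc3)c2c(c1)O[C@H](c1cc(OCc3ccccc3)c(OCc3ccccc3)c(OCc3ccccc3)c1)[C@@H](OCc3ccccc3)C2
F12 | step 10 | hydrogen glutarate of 9 (at O-3 of the catechin unit) | c3ccccc3COc1cc(OCc3ccccc3)c2c(c1)O[C@H](c1cc(OCc3ccccc3)c(OCc3ccccc3)c(OCc3ccccc3)c1)[C@@H](OCc3ccccc3)[C@@H]2c1c(OCc3ccccc3)cc(OCc3ccccc3)c2c1O[C@H](c1ccc(OCc3ccccc3)c(OCc3ccccc3)c1)[C@@H](OC(=O)CCCC(=O)O)C2OCCOCC
A1 | alternative 1 | benzylated trimer with a pinacolboryl group at C3 of the top unit | c3ccccc3COc1cc(OCc3ccccc3)c2c(c1)O[C@H](c1cc(OCc3ccccc3)c(OCc3ccccc3)c(OCc3ccccc3)c1)[C@@H](B3OC(C)(C)C(C)(C)O3)[C@@H]2c1c(OCc3ccccc3)cc(OCc3ccccc3)c2c1O[C@H](c1ccc(OCc3ccccc3)c(OCc3ccccc3)c1)[C@@H](OCc3ccccc3)[C@H]2c1c(OCc3ccccc3)cc(OCc3ccccc3)c2c1O[C@@H](c1ccc(OCc3ccccc3)c(OCc3ccccc3)c1)[C@H](OCc3ccccc3)C2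
A2 | alternative 1 | (E)-2-[2-(3,4,5-tris(benzyloxy)phenyl)ethenyl]-4,4,5,5-tetramethyl-1,3,2-dioxaborolane | CC1(C)OB(/C=C/c2cc(OCc3ccccc3)c(OCc3ccccc3)c(OCc3ccccc3)c2)OC1(C)C
A3 | alternative 1 | ortho-hydroxy diarylcarbinol at C8 of the middle unit of the benzylated catechin-(4β→8)-ent-catechin dimer (carbinol centre undefined) | OC(c1c(O)cc(OCc3ccccc3)cc1OCc3ccccc3)c1c(OCc3ccccc3)cc(OCc3ccccc3)c2c1O[C@H](c1ccc(OCc3ccccc3)c(OCc3ccccc3)c1)[C@@H](OCc3ccccc3)[C@H]2c1c(OCc3ccccc3)cc(OCc3ccccc3)c2c1O[C@@H](c1ccc(OCc3ccccc3)c(OCc3ccccc3)c1)[C@H](OCc3ccccc3)C2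
A4 | alternative 2 | benzylated gallocatechin-(4α→8)-dihydroflavonol C4 ketone with free O-3, (2R,3R) in the ketone unit | c3ccccc3COc1cc(OCc3ccccc3)c2c(c1)O[C@H](c1cc(OCc3ccccc3)c(OCc3ccccc3)c(OCc3ccccc3)c1)[C@@H](OCc3ccccc3)[C@@H]2c1c(OCc3ccccc3)cc(OCc3ccccc3)c2c1O[C@H](c1ccc(OCc3ccccc3)c(OCc3ccccc3)c1)[C@@H](O)C2=O
A5 | alternative 2 | trans chalcone epoxide (αR,βS) on the 2-hydroxy-4,6-bis(benzyloxy)aryl ketone bearing the top unit at C3 of that ring | c3ccccc3COc1cc(OCc3ccccc3)c2c(c1)O[C@H](c1cc(OCc3ccccc3)c(OCc3ccccc3)c(OCc3ccccc3)c1)[C@@H](OCc3ccccc3)[C@@H]2c1c(OCc3ccccc3)cc(OCc3ccccc3)c(C(=O)[C@@H]4O[C@H]4c5ccc(OCc3ccccc3)c(OCc3ccccc3)c5)c1O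
A6 | alternative 3 | benzylated trimer with free C3 hydroxyl on the top unit | c3ccccc3COc1cc(OCc3ccccc3)c2c(c1)O[C@H](c1cc(OCc3ccccc3)c(OCc3ccccc3)c(OCc3ccccc3)c1)[C@@H](O)[C@@H]2c1c(OCc3ccccc3)cc(OCc3ccccc3)c2c1O[C@H](c1ccc(OCc3ccccc3)c(OCc3ccccc3)c1)[C@@H](OCc3ccccc3)[C@H]2c1c(OCc3ccccc3)cc(OCc3ccccc3)c2c1O[C@@H](c1ccc(OCc3ccccc3)c(OCc3ccccc3)c1)[C@H](OCc3ccccc3)C2
A7 | alternative 3 | trans-2,3-dihydrobenzofuran with an exocyclic aryl carbinol at C2 and the middle unit at C3 (carbinol centre undefined) | OC(c1cc(OCc3ccccc3)c(OCc3ccccc3)c(OCc3ccccc3)c1)[C@@H]4Oc5cc(OCc3ccccc3)cc(OCc3ccccc3)c5[C@H]4c1c(OCc3ccccc3)cc(OCc3ccccc3)c2c1O[C@H](c1ccc(OCc3ccccc3)c(OCc3ccccc3)c1)[C@@H](OCc3ccccc3)[C@H]2c1c(OCc3ccccc3)cc(OCc3ccccc3)c2c1O[C@@H](c1ccc(OCc3ccccc3)c(OCc3ccccc3)c1)[C@H](OCc3ccccc3)C2
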